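## Retrosynthetic overview

1. Numbering follows drimane (ring A = C1–C5 and C10, ring B = C5–C10, C11 = the CH2O carbon on C9). The C3 tiglate and the C11 aryl ether are cut first (acylation; Mitsunobu reaction with umbelliferone) to a 3,8,11-triol. Its C8 methyl carbinol, C11 and C3–OH trace back to a C8 ketone (MeMgBr), a C8 silyl enol ether (formaldehyde Mukaiyama aldol at C9) and a C3 ketone (hydride).
2. Key disconnection: the C2–C3 bond of ring A. A cyclobutane (C9–C10–C1–C2) fused to a ring B ketone is opened by SmI2 at the C8 ketyl. The strain-released C2 becomes an organosamarium that attacks the C3 ester, so ring A closes as the four-membered ring opens, and the C8/C9 enolate is left for C11.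
3. The cyclobutane comes from [2+2] photocycloaddition of ethylene across C9=C10 of a ring B enone, which sets the quaternary C10. The C4–C5 bond and the C5 centre come from an Ireland–Claisen rearrangement of the isobutyrate of (R)-2-methylcyclohex-2-en-1-ol (Corey–Bakshi–Shibata reduction), followed by allylic oxidation at C8.
4. Order of rings: ring B is present from the start (2-methylcyclohex-2-en-1-one); the temporary cyclobutane is fused to it; ring A is formed last, in the key step, at the expense of the cyclobutane.
5. Enabling feature: in ring B the C8 oxygen sits next to C9, and C9 is bonded to the quaternary C10 that carries C1, so a C8 carbonyl can hold C2 on C9 and then eject it. In ring A the oxygenated C3 lies next to the quaternary C4 (gem-dimethyl), so it can be a non-enolisable ester, and the C4 and C1 arms are trans-diequatorial on C5 and C10, which places C2 next to C3.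

Key step: step 7

## Route

Step 1
Reactants: 1 2-methylcyclohex-2-en-1-one
Product: 2 (1R)-2-methylcyclohex-2-en-1-ol
Conditions: (S)-2-methyl-CBS-oxazaborolidine (cat.), BH3·SMe2, THF, −20 °C; MeOH quench
Reagents that add atoms: none
Why: Corey–Bakshi–Shibata reduction, in which the oxazaborolidine–borane complex should deliver hydride to one carbonyl face with the 2-methylvinyl branch acting as the large group, setting the R carbinol centre that later relays its chirality to C5.

Step 2
Reactants: 2 (1R)-2-methylcyclohex-2-en-1-ol; 3 2-methylpropanoyl chloride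
Product: 4 (1R)-2-methylcyclohex-2-en-1-yl 2-methylpropanoate
Conditions: Et3N, DMAP (cat.), CH2Cl2, 0 °C to rt
Reagents that add atoms: none
Why: DMAP-catalysed O-acylation of the allylic alcohol, which does not touch the carbinol centre and installs the isobutyrate that will become C3, C4 and the gem-dimethyl group.

Step 3
Reactants: 4 (1R)-2-methylcyclohex-2-en-1-yl 2-methylpropanoate
Product: 7 2-methyl-2-[(1S)-2-methylcyclohex-2-en-1-yl]propanoic acid, via silyl ketene acetal 5 (not isolated), via trimethylsilyl ester 6 (not isolated)
Conditions: LiN(iPr)2, THF, −78 °C; Me3SiCl; −78 to 60 °C; 1 M HCl work-up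
Reagents that add atoms: chlorotrimethylsilane, C[Si](C)(C)Cl
Why: Ireland–Claisen rearrangement, in which the tetrasubstituted silyl ketene acetal rearranges suprafacially across the ring so that the C4–C5 bond forms on the face that carried the allylic oxygen and the R carbinol centre is converted into the S centre at C5.

Step 4
Reactants: 7 2-methyl-2-[(1S)-2-methylcyclohex-2-en-1-yl]propanoic acid
Product: 8 methyl 2-methyl-2-[(1S)-2-methylcyclohex-2-en-1-yl]propanoate
Conditions: MeI, K2CO3, DMF, rt
Reagents that add atoms: iodomethane, CI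
Why: Carboxylate O-alkylation (SN2 at methyl), which avoids attack at the hindered acyl carbon and gives the non-enolisable C3 methyl ester needed as the electrophile of the key step.

Step 5
Reactants: 8 methyl 2-methyl-2-[(1S)-2-methylcyclohex-2-en-1-yl]propanoate
Product: 9 methyl 2-methyl-2-[(1S)-2-methyl-4-oxocyclohex-2-en-1-yl]propanoate
Conditions: Rh2(cap)4 (dirhodium tetrakis(caprolactamate), cat.), t-BuOOH, K2CO3, CH2Cl2, rt
Reagents that add atoms: tert-butyl hydroperoxide, CC(C)(C)OO
Why: Radical allylic C–H oxidation, which should occur at the only unhindered allylic methylene (C8), since the other allylic ring position (C5) is a tertiary C–H shielded by the quaternary C4, and which gives the C8 enone without touching the C5 centre.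

Step 6
Reactants: 9 methyl 2-methyl-2-[(1S)-2-methyl-4-oxocyclohex-2-en-1-yl]propanoate; 10 ethylene
Product: 11 methyl 2-methyl-2-[(1R,2S,6R)-1-methyl-5-oxobicyclo[4.2.0]octan-2-yl]propanoate
Conditions: hν (medium-pressure Hg lamp, Pyrex filter), ethylene-saturated CH2Cl2, −78 °C; then basic Al2O3
Reagents that add atoms: none
Why: Enone–alkene [2+2] photocycloaddition, in which the triplet enone should add ethylene across C9=C10 on the ring face opposite the bulky C5 side chain, setting the quaternary C10 (C1 trans to C4) and the cis-fused C9 centre, any trans-fused isomer being epimerised at C9 on alumina.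

Step 7
Reactants: 11 methyl 2-methyl-2-[(1R,2S,6R)-1-methyl-5-oxobicyclo[4.2.0]octan-2-yl]propanoate
Product: 14 (4aR,8aS)-1,1,4a-trimethyl-6-[(trimethylsilyl)oxy]-3,4,4a,7,8,8a-hexahydronaphthalen-2(1H)-one, via ring-opened radical enolate 12 (not isolated), via bicyclic keto enolate 13 (not isolated)
Conditions: SmI2 (2.2 equiv), HMPA, THF, −78 to 0 °C (slow addition of 11); Me3SiCl, Et3N, −78 °C; aq. NaHCO3
Reagents that add atoms: chlorotrimethylsilane, C[Si](C)(C)Cl
Why: Proposed new method: SmI2 should reduce the C8 ketone to a ketyl whose axial C9–C2 cyclobutane bond lies parallel to the carbonyl π system, so that strain-releasing β-scission gives the trivalent samarium enolate and a primary C2 radical (12), a second SmI2 reduces this radical to the C2 organosamarium, and that nucleophile attacks the C3 methyl ester with loss of methoxide (13) before Me3SiCl caps the enolate oxygen. The closest known reaction types are the SmI2- or dissolving-metal-induced reductive opening of cyclopropyl and cyclobutyl ketones obtained from enone photoadducts and the SmI2-mediated intramolecular nucleophilic acyl substitution of iodoalkyl esters; here the ring opening itself generates the carbon nucleophile. Ring A is closed by a 6-exo-trig attack of C2 on the C3 carbonyl, which forms the C2–C3 bond, and the ring fusion can only be trans because the C1 and C4 arms already stand trans-diequatorial on C10 and C5. No new stereocentre arises: C5 and C10 are carried through unchanged and the C9 centre is erased into the enol ether. The step needs cleavage of the external C9–C2 bond and not of the ring-fusion bond C9–C10, which the axial position of C9–C2 in the chair anchored by the equatorial C5 substituent should secure, and it needs a C3 electrophile that SmI2 neither reduces nor deprotonates, which the ester on the quaternary C4 provides.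

Step 8
Reactants: 14 (4aR,8aS)-1,1,4a-trimethyl-6-[(trimethylsilyl)oxy]-3,4,4a,7,8,8a-hexahydronaphthalen-2(1H)-one
Product: 15 (2R,4aR,8aS)-1,1,4a-trimethyl-6-[(trimethylsilyl)oxy]-1,2,3,4,4a,7,8,8a-octahydronaphthalen-2-ol
Conditions: LiAlH(OtBu)3, THF, 0 °C; aq. potassium sodium tartrate work-up
Reagents that add atoms: none
Why: Hydride reduction of the 4,4-dimethyl-3-ketone, in which axial delivery on the face opposite the axial C4 methyl should give the equatorial C3 alcohol (3R, cis to the C10 methyl) while the aprotic conditions spare the silyl enol ether.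

Step 9
Reactants: 15 (2R,4aR,8aS)-1,1,4a-trimethyl-6-[(trimethylsilyl)oxy]-1,2,3,4,4a,7,8,8a-octahydronaphthalen-2-ol; 16 formaldehyde
Product: 17 (1S,4aS,6R,8aR)-6-hydroxy-1-(hydroxymethyl)-5,5,8a-trimethyloctahydronaphthalen-2(1H)-one
Conditions: aq. HCHO, Yb(OTf)3 (cat.), THF, rt
Reagents that add atoms: none
Why: Lewis acid-catalysed Mukaiyama aldol (hydroxymethylation) of the regiodefined silyl enol ether, in which formaldehyde should approach C9 axially on the face opposite the adjacent axial C10 methyl and so place C11 trans to that methyl (9S).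

Step 10
Reactants: 17 (1S,4aS,6R,8aR)-6-hydroxy-1-(hydroxymethyl)-5,5,8a-trimethyloctahydronaphthalen-2(1H)-one
Product: 18 (1S,2R,4aS,6R,8aR)-1-(hydroxymethyl)-2,5,5,8a-tetramethyldecahydronaphthalene-2,6-diol
Conditions: MeMgBr (5 equiv), THF, −78 to 0 °C; aq. NH4Cl
Reagents that add atoms: methylmagnesium bromide, C[Mg]Br
Why: Grignard 1,2-addition to the C8 ketone, in which the axial C10 methyl blocks the axial approach so that methyl should enter equatorially and give the axial tertiary alcohol cis to the C10 methyl (8R), the two free hydroxyls being carried as magnesium alkoxides.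

Step 11
Reactants: 18 (1S,2R,4aS,6R,8aR)-1-(hydroxymethyl)-2,5,5,8a-tetramethyldecahydronaphthalene-2,6-diol; 19 7-hydroxy-2H-chromen-2-one (umbelliferone)
Product: 20 7-{[(1S,2R,4aS,6R,8aR)-2,6-dihydroxy-2,5,5,8a-tetramethyldecahydronaphthalen-1-yl]methoxy}-2H-chromen-2-one
Conditions: PPh3, DIAD, THF, 0 °C to rt
Reagents that add atoms: none
Why: Mitsunobu etherification, in which the acidic phenol displaces the activated primary C11 hydroxyl (no stereocentre involved) while the hindered secondary C3 and tertiary C8 hydroxyls should stay unactivated.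

Step 12
Reactants: 20 7-{[(1S,2R,4aS,6R,8aR)-2,6-dihydroxy-2,5,5,8a-tetramethyldecahydronaphthalen-1-yl]methoxy}-2H-chromen-2-one; 21 (2E)-2-methylbut-2-enoyl chloride (tigloyl chloride)
Product: 22 (2R,4aR,5S,6R,8aS)-6-hydroxy-1,1,4a,6-tetramethyl-5-{[(2-oxo-2H-chromen-7-yl)oxy]methyl}decahydronaphthalen-2-yl (2E)-2-methylbut-2-enoate
Conditions: pyridine, DMAP (cat.), CH2Cl2, 0 to 40 °C
Reagents that add atoms: none
Why: DMAP-catalysed O-acylation of the equatorial secondary C3 hydroxyl, which retains the C3 configuration and the E geometry of the acyl group, the axial tertiary C8 hydroxyl being too hindered to react.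

## Compound list

1 | 2-methylcyclohex-2-en-1-one | CC1=CCCCC1=O | starting material
2 | (1R)-2-methylcyclohex-2-en-1-ol | O[C@@H]1CCCC=C1C | intermediate
3 | 2-methylpropanoyl chloride (isobutyryl chloride) | CC(C)C(Cl)=O | starting material
4 | (1R)-2-methylcyclohex-2-en-1-yl 2-methylpropanoate | CC(C)C(=O)O[C@@H]1CCCC=C1C | intermediate
5 | trimethyl[(2-methyl-1-{[(1R)-2-methylcyclohex-2-en-1-yl]oxy}prop-1-en-1-yl)oxy]silane (silyl ketene acetal, formed in the flask) | CC(C)=C(O[Si](C)(C)C)O[C@@H]1CCCC=C1C | intermediate
6 | trimethylsilyl 2-methyl-2-[(1S)-2-methylcyclohex-2-en-1-yl]propanoate (formed in the flask) | C[Si](C)(C)OC(=O)C(C)(C)[C@H]1CCCC=C1C | intermediate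
7 | 2-methyl-2-[(1S)-2-methylcyclohex-2-en-1-yl]propanoic acid | OC(=O)C(C)(C)[C@H]1CCCC=C1C | intermediate
8 | methyl 2-methyl-2-[(1S)-2-methylcyclohex-2-en-1-yl]propanoate | COC(=O)C(C)(C)[C@H]1CCCC=C1C | intermediate
9 | methyl 2-methyl-2-[(1S)-2-methyl-4-oxocyclohex-2-en-1-yl]propanoate | COC(=O)C(C)(C)[C@H]1CCC(=O)C=C1C | intermediate
10 | ethylene | C=C | starting material
11 | methyl 2-methyl-2-[(1R,2S,6R)-1-methyl-5-oxobicyclo[4.2.0]octan-2-yl]propanoate (cis-fused cyclobutane on the face opposite the side chain) | COC(=O)C(C)(C)[C@H]1CCC(=O)[C@@H]2CC[C@]12C | intermediate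
12 | ring-opened radical enolate: diiodosamarium (trivalent) enolate of methyl 2-methyl-2-[(1S,2R)-2-methyl-4-oxocyclohexyl]propanoate carrying a CH2CH2 radical chain on the methyl-bearing ring carbon (C10; radical at C2), formed in the flask | COC(=O)C(C)(C)[C@H]1CCC(O[Sm](I)I)=C[C@]1(C)C[CH2] | intermediate
13 | bicyclic keto enolate: diiodosamarium (trivalent) C8 enolate of (4aR,8aS)-1,1,4a-trimethyloctahydronaphthalene-2,6-dione (ring A closed), formed in the flask | O=C1CC[C@]2(C)[C@H](CCC(O[Sm](I)I)=C2)C1(C)C | intermediate
14 | (4aR,8aS)-1,1,4a-trimethyl-6-[(trimethylsilyl)oxy]-3,4,4a,7,8,8a-hexahydronaphthalen-2(1H)-one | O=C1CC[C@]2(C)[C@H](CCC(O[Si](C)(C)C)=C2)C1(C)C | intermediate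
15 | (2R,4aR,8aS)-1,1,4a-trimethyl-6-[(trimethylsilyl)oxy]-1,2,3,4,4a,7,8,8a-octahydronaphthalen-2-ol | O[C@@H]1CC[C@]2(C)[C@H](CCC(O[Si](C)(C)C)=C2)C1(C)C | intermediate
16 | formaldehyde | C=O | starting material
17 | (1S,4aS,6R,8aR)-6-hydroxy-1-(hydroxymethyl)-5,5,8a-trimethyloctahydronaphthalen-2(1H)-one | O[C@@H]1CC[C@]2(C)[C@H](CCC(=O)[C@@H]2CO)C1(C)C | intermediate
18 | (1S,2R,4aS,6R,8aR)-1-(hydroxymethyl)-2,5,5,8a-tetramethyldecahydronaphthalene-2,6-diol | O[C@@H]1CC[C@]2(C)[C@H](CC[C@@](C)(O)[C@@H]2CO)C1(C)C | intermediate
19 | 7-hydroxy-2H-chromen-2-one (umbelliferone) | Oc1ccc2ccc(=O)oc2c1 | starting material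
20 | 7-{[(1S,2R,4aS,6R,8aR)-2,6-dihydroxy-2,5,5,8a-tetramethyldecahydronaphthalen-1-yl]methoxy}-2H-chromen-2-one | O[C@@H]1CC[C@]2(C)[C@H](CC[C@@](C)(O)[C@@H]2COc2ccc3ccc(=O)oc3c2)C1(C)C | intermediate
21 | (2E)-2-methylbut-2-enoyl chloride (tigloyl chloride) | C/C=C(\C)C(Cl)=O | starting material
22 | (2R,4aR,5S,6R,8aS)-6-hydroxy-1,1,4a,6-tetramethyl-5-{[(2-oxo-2H-chromen-7-yl)oxy]methyl}decahydronaphthalen-2-yl (2E)-2-methylbut-2-enoate | C/C=C(\C)C(=O)O[C@@H]1CC[C@]2(C)[C@H](CC[C@@](C)(O)[C@@H]2COc2ccc3ccc(=O)oc3c2)C1(C)C | target

## Step count and risks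

Total step count: 12. Longest linear sequence: 12 steps (1 to 22); all other starting materials enter as purchased reagents.

Steps most likely to fail:

Step 7. The ketyl may be reduced further or couple instead of fragmenting, the ring-fusion bond may break in place of the external one, or the C2 organosamarium may be protonated before it acylates. The fallback separates ring opening from ring closure and uses only known reaction types. It sets out from 11: Me3SiI (from Me3SiCl and NaI, Et3N buffer, MeCN/CH2Cl2, low temperature) should open the cyclobutyl ketone by homoconjugate attack of iodide at C2, giving methyl 2-[(1S,2R)-2-(2-iodoethyl)-2-methyl-4-[(trimethylsilyl)oxy]cyclohex-3-en-1-yl]-2-methylpropanoate F1. The isolated iodide would then be cyclised by SmI2 with catalytic Fe(dbm)3 in THF (intramolecular nucleophilic acyl substitution of an iodoalkyl ester), which comes back to the route at 14.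

Step 6. The photocycloaddition may show poor facial selectivity at C10, or the enone may deconjugate photochemically. The fallback builds the quaternary centre by ionic conjugate addition and never forms the cyclobutane. It sets out from 9: vinylmagnesium bromide with CuBr·SMe2 and Me3SiCl in THF at −78 °C should add the vinyl group to C10 anti to the C5 substituent and trap the enolate as methyl 2-[(1S,2R)-2-ethenyl-2-methyl-4-[(trimethylsilyl)oxy]cyclohex-3-en-1-yl]-2-methylpropanoate F2. Hydrozirconation of the vinyl group with Cp2Zr(H)Cl followed by iodinolysis with I2 would give the iodide F1 described above, and its SmI2/Fe(dbm)3 cyclisation comes back to the route at 14.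

Step 10. The methyl addition to C8 may show poor facial selectivity, because the axial C11 group hinders the equatorial approach while the C10 methyl hinders the axial one. The fallback replaces kinetic carbonyl addition by reversible methylene transfer and hydride opening. It sets out from 17: dimethylsulfoxonium methylide (Me3S(O)I, NaH, DMSO; Corey–Chaykovsky reaction) should close the spiro-epoxide with the new C–C bond equatorial and the oxygen axial, giving (1'S,2R,4a'S,6'R,8a'R)-1'-(hydroxymethyl)-5',5',8a'-trimethyloctahydro-1'H-spiro[oxirane-2,2'-naphthalen]-6'-ol F3. LiEt3BH in THF would open the epoxide at its CH2 terminus to the tertiary alcohol, which comes back to the route at 18.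

Further compounds
F1 | step 7 | methyl 2-[(1S,2R)-2-(2-iodoethyl)-2-methyl-4-[(trimethylsilyl)oxy]cyclohex-3-en-1-yl]-2-methylpropanoate | COC(=O)C(C)(C)[C@H]1CCC(O[Si](C)(C)C)=C[C@]1(C)CCI
F2 | step 6 | methyl 2-[(1S,2R)-2-ethenyl-2-methyl-4-[(trimethylsilyl)oxy]cyclohex-3-en-1-yl]-2-methylpropanoate | COC(=O)C(C)(C)[C@H]1CCC(O[Si](C)(C)C)=C[C@]1(C)C=C
F3 | step 10 | (1'S,2R,4a'S,6'R,8a'R)-1'-(hydroxymethyl)-5',5',8a'-trimethyloctahydro-1'H-spiro[oxirane-2,2'-naphthalen]-6'-ol (C8 spiro-epoxide, oxygen axial and cis to the C10 methyl) | O[C@@H]1CC[C@]2(C)[C@H](CC[C@]3(CO3)[C@@H]2CO)C1(C)C
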